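**Retrosynthetic overview**
- Last C–C bond: trans-selective C3-benzylation of a (4R)-γ-butyrolactone that already carries the finished dihydrobenzofuran, using an erythro glycerol aryl ether benzyl bromide; then debenzylation.
- Key step: the γ-lactone and the 2,3-dihydrofuran ring close together in one acid treatment of an acyclic triol tert-butyl ester (MOM loss, lactonisation, phenol capture of a benzylic cation).
- That triol comes from one arene carrying two Evans imides: (R)-auxiliary benzylation of a succinate imide (future lactone C4), Pd α-arylation to add an arylacetyl imide, (S)-auxiliary boron syn-aldol (future benzofuran C3), then one LiBH4 reduction that removes both auxiliaries.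
- The (7R,8S)-erythro glycerol ether comes from a MgCl2-catalysed anti-aldol of an aryloxyacetyl imide built on methyl vanillate.
- Ring order: benzene rings are bought; lactone and dihydrofuran form simultaneously (step 10); a temporary 1,3-dioxane exists only on the side fragment.

Assumption: the N-acetyl and N-chloroacetyl derivatives of (S)-4-benzyl-1,3-oxazolidin-2-one are bought as catalogue compounds (each is otherwise one N-acylation from the parent auxiliary).

**Route**

Step 1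
Reactants: 1 mono-tert-butyl succinate; 2 (R)-4-benzyl-1,3-oxazolidin-2-one
Product: 4 tert-butyl 4-[(4R)-4-benzyl-2-oxo-1,3-oxazolidin-3-yl]-4-oxobutanoate, via mixed pivalic anhydride 3 (not isolated)
Conditions: t-BuCOCl, Et3N, THF, −20 °C; then LiCl, 2, −20 °C → rt
Reagents that add atoms: none
Why: One-pot mixed-anhydride N-acylation of an oxazolidinone (LiCl-promoted acyl transfer), the standard preparation of Evans imides; no stereocentre is formed.

Step 2
Reactants: 5 5-bromovanillin (3-bromo-4-hydroxy-5-methoxybenzaldehyde)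
Product: 6 3-bromo-5-methoxy-4-(methoxymethoxy)benzaldehyde
Conditions: MeOCH2Cl, i-Pr2NEt, CH2Cl2, 0 °C → rt
Reagents that add atoms: chloromethyl methyl ether, COCCl
Why: O-alkylation of the acidic phenol gives a MOM ether that survives hydride, strong base, Pd catalysis and boron triflate and is removed later by the acid of the key step.

Step 3
Reactants: 6 3-bromo-5-methoxy-4-(methoxymethoxy)benzaldehyde
Product: 7 [3-bromo-5-methoxy-4-(methoxymethoxy)phenyl]methanol
Conditions: NaBH4, MeOH, 0 °C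
Reagents that add atoms: none
Why: Chemoselective borohydride reduction of the aldehyde; the aryl bromide and the MOM ether are inert.

Step 4
Reactants: 7 [3-bromo-5-methoxy-4-(methoxymethoxy)phenyl]methanol
Product: 8 1-bromo-5-(bromomethyl)-3-methoxy-2-(methoxymethoxy)benzene
Conditions: CBr4, PPh3, CH2Cl2, 0 °C
Reagents that add atoms: carbon tetrabromide, BrC(Br)(Br)Br
Why: Appel bromination converts the benzylic alcohol into the bromide under neutral conditions that leave the MOM acetal intact.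

Step 5
Reactants: 4 tert-butyl 4-[(4R)-4-benzyl-2-oxo-1,3-oxazolidin-3-yl]-4-oxobutanoate; 8 1-bromo-5-(bromomethyl)-3-methoxy-2-(methoxymethoxy)benzene
Product: 9 tert-butyl (3R)-4-[(4R)-4-benzyl-2-oxo-1,3-oxazolidin-3-yl]-3-{[3-bromo-5-methoxy-4-(methoxymethoxy)phenyl]methyl}-4-oxobutanoate
Conditions: NaN(SiMe3)2, THF, −78 °C; then 8, −78 → −40 °C
Reagents that add atoms: none
Why: Evans asymmetric alkylation, in which the chelated sodium Z-enolate of the (R)-imide is benzylated on the face opposite the auxiliary benzyl group, setting the future lactone C4 as (R) while the aryl bromide is untouched.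

Step 6
Reactants: 10 (S)-3-acetyl-4-benzyl-1,3-oxazolidin-2-one
Product: 11 (S)-4-benzyl-3-[1-(trimethylsilyloxy)ethenyl]-1,3-oxazolidin-2-one
Conditions: Me3SiOTf, Et3N, CH2Cl2, 0 °C; used crude
Reagents that add atoms: trimethylsilyl trifluoromethanesulfonate, C[Si](C)(C)OS(=O)(=O)C(F)(F)F
Why: Soft enolisation and O-silylation of the acetyl imide gives the silyl ketene N,O-acetal that serves as a neutral enolate equivalent; no stereocentre is formed.

Step 7
Reactants: 9 the aryl bromide imide from step 5; 11 (S)-4-benzyl-3-[1-(trimethylsilyloxy)ethenyl]-1,3-oxazolidin-2-one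
Product: 12 tert-butyl (3R)-4-[(4R)-4-benzyl-2-oxo-1,3-oxazolidin-3-yl]-3-{[3-{2-[(4S)-4-benzyl-2-oxo-1,3-oxazolidin-3-yl]-2-oxoethyl}-5-methoxy-4-(methoxymethoxy)phenyl]methyl}-4-oxobutanoate
Conditions: Pd(dba)2 (5 mol%), P(t-Bu)3 (10 mol%), ZnF2 (0.6 equiv), DMF, 80 °C
Reagents that add atoms: none
Why: Hartwig-type palladium-catalysed α-arylation of an imide trimethylsilyl enolate (oxidative addition of the aryl bromide to zerovalent palladium, ZnF2-mediated transmetalation, reductive elimination) installs the arylacetyl imide under near-neutral conditions that spare the α-branched imide, the ester and the MOM ether; the acetyl-imide enolate is an untested extension of the propionyl-imide precedent.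

Step 8
Reactants: 12 the bis-imide from step 7; 13 4-(benzyloxy)-3-methoxybenzaldehyde
Product: 14 tert-butyl (3R)-4-[(4R)-4-benzyl-2-oxo-1,3-oxazolidin-3-yl]-3-{[3-{(2S,3S)-1-[(4S)-4-benzyl-2-oxo-1,3-oxazolidin-3-yl]-3-[4-(benzyloxy)-3-methoxyphenyl]-3-hydroxy-1-oxopropan-2-yl}-5-methoxy-4-(methoxymethoxy)phenyl]methyl}-4-oxobutanoate
Conditions: n-Bu2BOTf, i-Pr2NEt, CH2Cl2, −78 → 0 °C; then 13, −78 → 0 °C; pH 7 buffer, MeOH, H2O2, 0 °C
Reagents that add atoms: none
Why: Evans boron syn-aldol, in which only the arylacetyl imide has an enolisable CH2 and its Z-boron enolate adds through a Zimmerman–Traxler chair on the face set by the (S)-auxiliary to give the (2S,3S) syn adduct, fixing the future benzofuran C3 (the carbinol centre is re-set in step 10).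

Step 9
Reactants: 14 the syn-aldol bis-imide from step 8
Product: 15 tert-butyl (3R)-4-{3-[(1S,2R)-1-[4-(benzyloxy)-3-methoxyphenyl]-1,3-dihydroxypropan-2-yl]-5-methoxy-4-(methoxymethoxy)phenyl}-3-(hydroxymethyl)butanoate
Conditions: LiBH4, MeOH, THF, 0 °C; aq. NH4Cl
Reagents that add atoms: none
Why: Reductive cleavage of N-acyl oxazolidinones by LiBH4 removes both auxiliaries at once (imide to CH2OH) while the tert-butyl ester survives; no stereocentre is touched (the aryl-bearing carbon only changes descriptor from S to R).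

Step 10
Reactants: 15 the triol tert-butyl ester from step 9
Product: 16 (4R)-4-{[(2S,3R)-2-[4-(benzyloxy)-3-methoxyphenyl]-3-(hydroxymethyl)-7-methoxy-2,3-dihydro-1-benzofuran-5-yl]methyl}oxolan-2-one
Conditions: CF3CO2H–CH2Cl2–H2O (20:78:2), 0 °C → rt; then NaHCO3, MeOH
Reagents that add atoms: none
Why: Acid-triggered double cyclisation in one operation: MOM loss frees the phenol, which captures the para-benzyloxy-stabilised benzylic cation 5-exo to give the thermodynamically favoured 2,3-trans-dihydrobenzofuran (C2 set as S by the fixed C3 centre, ionisation being reversible), while the γ-hydroxy tert-butyl ester lactonises to the γ-butyrolactone.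

Step 11
Reactants: 17 methyl vanillate (methyl 4-hydroxy-3-methoxybenzoate); 18 (S)-4-benzyl-3-(chloroacetyl)-1,3-oxazolidin-2-one
Product: 19 methyl 4-{2-[(4S)-4-benzyl-2-oxo-1,3-oxazolidin-3-yl]-2-oxoethoxy}-3-methoxybenzoate
Conditions: K2CO3, NaI (cat.), acetone, rt
Reagents that add atoms: none
Why: Williamson-type displacement at the strongly activated α-chloro imide by the weakly basic para-ester phenoxide (Finkelstein catalysis by NaI) outruns acyl transfer; no stereocentre is formed.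

Step 12
Reactants: 19 the aryloxyacetyl imide from step 11; 13 4-(benzyloxy)-3-methoxybenzaldehyde
Product: 21 methyl 4-{[(2R,3R)-1-[(4S)-4-benzyl-2-oxo-1,3-oxazolidin-3-yl]-3-[4-(benzyloxy)-3-methoxyphenyl]-3-hydroxy-1-oxopropan-2-yl]oxy}-3-methoxybenzoate, via O-trimethylsilyl aldol ether 20 (not isolated)
Conditions: MgCl2 (20 mol%), Et3N, Me3SiCl, EtOAc, rt; then 0.5 M aq. HCl, THF, 0 °C
Reagents that add atoms: none
Why: Evans magnesium-halide-catalysed direct anti-aldol, in which Et3N enolises the MgCl2-chelated imide to the chelated Z-enolate that adds to the aldehyde through a boat transition state on the face away from the auxiliary benzyl group (the same face as an Evans alkylation), with Me3SiCl turning the catalyst over, so the (2R,3R) anti adduct forms, which is the (7R,8S)-erythro unit after reduction.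

Step 13
Reactants: 21 the anti-aldol imide from step 12
Product: 22 (1R,2S)-1-[4-(benzyloxy)-3-methoxyphenyl]-2-[4-(hydroxymethyl)-2-methoxyphenoxy]propane-1,3-diol
Conditions: LiBH4, MeOH, THF, 0 → 45 °C; aq. NH4Cl
Reagents that add atoms: none
Why: LiBH4 cleaves the imide reductively at 0 °C and on warming reduces the aryl methyl ester, giving the erythro triol without touching either stereocentre (the ether carbon only changes descriptor from R to S).

Step 14
Reactants: 22 the erythro triol from step 13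
Product: 23 (4-{[(4R,5S)-4-[4-(benzyloxy)-3-methoxyphenyl]-2,2-dimethyl-1,3-dioxan-5-yl]oxy}-3-methoxyphenyl)methanol
Conditions: Me2C(OMe)2, pyridinium p-toluenesulfonate (cat.), CH2Cl2, rt
Reagents that add atoms: 2,2-dimethoxypropane, COC(C)(C)OC
Why: Transketalisation selects the 1,3-diol as the six-membered acetonide and leaves the isolated benzylic alcohol free (any mixed ketal there falls off on aqueous work-up).

Step 15
Reactants: 23 the acetonide alcohol from step 14
Product: 24 (4R,5S)-4-[4-(benzyloxy)-3-methoxyphenyl]-5-[4-(bromomethyl)-2-methoxyphenoxy]-2,2-dimethyl-1,3-dioxane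
Conditions: CBr4, PPh3, 2,6-lutidine, CH2Cl2, 0 °C; used at once
Reagents that add atoms: carbon tetrabromide, BrC(Br)(Br)Br
Why: Appel bromination under buffered neutral conditions gives the reactive para-alkoxybenzyl bromide without opening the acetonide.

Step 16
Reactants: 16 the lactone–dihydrobenzofuran from step 10; 24 the benzyl bromide from step 15
Product: 26 (3R,4R)-4-{[(2S,3R)-2-[4-(benzyloxy)-3-methoxyphenyl]-3-(hydroxymethyl)-7-methoxy-2,3-dihydro-1-benzofuran-5-yl]methyl}-3-[(4-{[(1R,2S)-1-[4-(benzyloxy)-3-methoxyphenyl]-1,3-dihydroxypropan-2-yl]oxy}-3-methoxyphenyl)methyl]oxolan-2-one, via acetonide-protected lactone 25 (not isolated)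
Conditions: LiN(SiMe3)2 (2.2 equiv), THF, −78 °C; then 24, −78 → −40 °C; then 2 M aq. HCl, rt
Reagents that add atoms: none
Why: C-selective alkylation of the alkoxide–lactone enolate dianion (as in Fráter–Seebach chemistry), in which the benzyl bromide enters anti to the C4 substituent to give the 3,4-trans (3R,4R) lactone, followed by acetonide hydrolysis in the acidic quench.

Step 17
Reactants: 26 the bis-benzyl ether from step 16
Product: 27 CNP0298853.1, (3R,4R)-3-[(4-{[(1R,2S)-1,3-dihydroxy-1-(4-hydroxy-3-methoxyphenyl)propan-2-yl]oxy}-3-methoxyphenyl)methyl]-4-{[(2S,3R)-2-(4-hydroxy-3-methoxyphenyl)-3-(hydroxymethyl)-7-methoxy-2,3-dihydro-1-benzofuran-5-yl]methyl}oxolan-2-one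
Conditions: H2 (1 atm), 10% Pd/C, EtOAc–MeOH, rt
Reagents that add atoms: none
Why: Catalytic hydrogenolysis of the two aryl benzyl ethers under neutral conditions, where the secondary benzylic alcohol and the benzylic C–O bond of the dihydrobenzofuran cleave much more slowly; no stereocentre is affected.

**Compound list**
1 | mono-tert-butyl succinate (4-tert-butoxy-4-oxobutanoic acid) | CC(C)(C)OC(=O)CCC(=O)O | starting material
2 | (R)-4-benzyl-1,3-oxazolidin-2-one | O=C1N[C@H](Cc2ccccc2)CO1 | starting material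
3 | mixed pivalic anhydride of 1 | CC(C)(C)OC(=O)CCC(=O)OC(=O)C(C)(C)C | intermediate
4 | tert-butyl 4-[(4R)-4-benzyl-2-oxo-1,3-oxazolidin-3-yl]-4-oxobutanoate | CC(C)(C)OC(=O)CCC(=O)N1[C@H](Cc2ccccc2)COC1=O | intermediate
5 | 5-bromovanillin | O=Cc1cc(Br)c(O)c(OC)c1 | starting material
6 | 3-bromo-5-methoxy-4-(methoxymethoxy)benzaldehyde | O=Cc1cc(Br)c(OCOC)c(OC)c1 | intermediate
7 | [3-bromo-5-methoxy-4-(methoxymethoxy)phenyl]methanol | OCc1cc(Br)c(OCOC)c(OC)c1 | intermediate
8 | 1-bromo-5-(bromomethyl)-3-methoxy-2-(methoxymethoxy)benzene | BrCc1cc(Br)c(OCOC)c(OC)c1 | intermediate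
9 | tert-butyl (3R)-4-[(4R)-4-benzyl-2-oxo-1,3-oxazolidin-3-yl]-3-{[3-bromo-5-methoxy-4-(methoxymethoxy)phenyl]methyl}-4-oxobutanoate | CC(C)(C)OC(=O)C[C@@H](Cc1cc(Br)c(OCOC)c(OC)c1)C(=O)N1[C@H](Cc2ccccc2)COC1=O | intermediate
10 | (S)-3-acetyl-4-benzyl-1,3-oxazolidin-2-one | CC(=O)N1[C@@H](Cc2ccccc2)COC1=O | starting material
11 | (S)-4-benzyl-3-[1-(trimethylsilyloxy)ethenyl]-1,3-oxazolidin-2-one | C=C(O[Si](C)(C)C)N1[C@@H](Cc2ccccc2)COC1=O | intermediate
12 | tert-butyl (3R)-4-[(4R)-4-benzyl-2-oxo-1,3-oxazolidin-3-yl]-3-{[3-{2-[(4S)-4-benzyl-2-oxo-1,3-oxazolidin-3-yl]-2-oxoethyl}-5-methoxy-4-(methoxymethoxy)phenyl]methyl}-4-oxobutanoate | CC(C)(C)OC(=O)C[C@@H](Cc1cc(CC(=O)N2[C@@H](Cc3ccccc3)COC2=O)c(OCOC)c(OC)c1)C(=O)N1[C@H](Cc2ccccc2)COC1=O | intermediate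
13 | 4-(benzyloxy)-3-methoxybenzaldehyde | O=Cc1ccc(OCc2ccccc2)c(OC)c1 | starting material
14 | syn-aldol bis-imide: 12 with the arylacetyl CH2 turned into (2S)-CH bearing (3S)-CH(OH)[4-(benzyloxy)-3-methoxyphenyl] | CC(C)(C)OC(=O)C[C@@H](Cc1cc([C@H](C(=O)N2[C@@H](Cc3ccccc3)COC2=O)[C@H](O)c2ccc(OCc3ccccc3)c(OC)c2)c(OCOC)c(OC)c1)C(=O)N1[C@H](Cc2ccccc2)COC1=O | intermediate
15 | tert-butyl (3R)-4-{3-[(1S,2R)-1-[4-(benzyloxy)-3-methoxyphenyl]-1,3-dihydroxypropan-2-yl]-5-methoxy-4-(methoxymethoxy)phenyl}-3-(hydroxymethyl)butanoate | CC(C)(C)OC(=O)C[C@@H](Cc1cc([C@H](CO)[C@H](O)c2ccc(OCc3ccccc3)c(OC)c2)c(OCOC)c(OC)c1)CO | intermediate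
16 | (4R)-4-{[(2S,3R)-2-[4-(benzyloxy)-3-methoxyphenyl]-3-(hydroxymethyl)-7-methoxy-2,3-dihydro-1-benzofuran-5-yl]methyl}oxolan-2-one | O=C1C[C@@H](Cc2cc(OC)c3c(c2)[C@H](CO)[C@@H](c2ccc(OCc4ccccc4)c(OC)c2)O3)CO1 | intermediate
17 | methyl vanillate | COC(=O)c1ccc(O)c(OC)c1 | starting material
18 | (S)-4-benzyl-3-(chloroacetyl)-1,3-oxazolidin-2-one | ClCC(=O)N1[C@@H](Cc2ccccc2)COC1=O | starting material
19 | methyl 4-{2-[(4S)-4-benzyl-2-oxo-1,3-oxazolidin-3-yl]-2-oxoethoxy}-3-methoxybenzoate | COC(=O)c1ccc(OCC(=O)N2[C@@H](Cc3ccccc3)COC2=O)c(OC)c1 | intermediate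
20 | O-trimethylsilyl ether of 21 | COc1cc([C@@H](O[Si](C)(C)C)[C@H](C(=O)N2[C@@H](Cc3ccccc3)COC2=O)Oc2ccc(C(=O)OC)cc2OC)ccc1OCc1ccccc1 | intermediate
21 | methyl 4-{[(2R,3R)-1-[(4S)-4-benzyl-2-oxo-1,3-oxazolidin-3-yl]-3-[4-(benzyloxy)-3-methoxyphenyl]-3-hydroxy-1-oxopropan-2-yl]oxy}-3-methoxybenzoate (anti) | COc1cc([C@@H](O)[C@H](C(=O)N2[C@@H](Cc3ccccc3)COC2=O)Oc2ccc(C(=O)OC)cc2OC)ccc1OCc1ccccc1 | intermediate
22 | (1R,2S)-1-[4-(benzyloxy)-3-methoxyphenyl]-2-[4-(hydroxymethyl)-2-methoxyphenoxy]propane-1,3-diol (erythro) | COc1cc([C@@H](O)[C@H](CO)Oc2ccc(CO)cc2OC)ccc1OCc1ccccc1 | intermediate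
23 | (4-{[(4R,5S)-4-[4-(benzyloxy)-3-methoxyphenyl]-2,2-dimethyl-1,3-dioxan-5-yl]oxy}-3-methoxyphenyl)methanol | COc1cc([C@H]2OC(C)(C)OC[C@@H]2Oc2ccc(CO)cc2OC)ccc1OCc1ccccc1 | intermediate
24 | (4R,5S)-4-[4-(benzyloxy)-3-methoxyphenyl]-5-[4-(bromomethyl)-2-methoxyphenoxy]-2,2-dimethyl-1,3-dioxane | COc1cc([C@H]2OC(C)(C)OC[C@@H]2Oc2ccc(CBr)cc2OC)ccc1OCc1ccccc1 | intermediate
25 | acetonide of 26 (3R,4R trans lactone) | COc1cc([C@H]2OC(C)(C)OC[C@@H]2Oc2ccc(C[C@H]3C(=O)OC[C@@H]3Cc3cc(OC)c4c(c3)[C@H](CO)[C@@H](c3ccc(OCc5ccccc5)c(OC)c3)O4)cc2OC)ccc1OCc1ccccc1 | intermediate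
26 | bis-O-benzyl ether of the target (both phenols benzylated) | COc1cc([C@@H](O)[C@H](CO)Oc2ccc(C[C@H]3C(=O)OC[C@@H]3Cc3cc(OC)c4c(c3)[C@H](CO)[C@@H](c3ccc(OCc5ccccc5)c(OC)c3)O4)cc2OC)ccc1OCc1ccccc1 | intermediate
27 | CNP0298853.1 | COc1cc([C@@H](O)[C@H](CO)Oc2ccc(C[C@H]3C(=O)OC[C@@H]3Cc3cc(OC)c4c(c3)[C@H](CO)[C@@H](c3ccc(O)c(OC)c3)O4)cc2OC)ccc1O | target

**Totals and risks**

Total step count: 17. Longest linear sequence: 10 steps (5 to 27 through steps 2, 3, 4, 5, 7, 8, 9, 10, 16, 17).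

Steps most likely to fail:

Step 7 (Pd α-arylation). The aryl bromide is electron-rich and ortho-alkoxy-substituted, and the acetyl-imide silyl enolate has no direct precedent. Fallback: the acetic acid arm is built from an allyl group instead. Setting out from 9, Stille coupling with allyltributylstannane (Pd(PPh3)4, LiCl, DMF, 90 °C) gives the allyl arene F1. Lemieux–Johnson cleavage (OsO4 cat., NaIO4, 2,6-lutidine, dioxane–H2O) gives the arylacetaldehyde F2. Pinnick oxidation (NaClO2, NaH2PO4, 2-methyl-2-butene, t-BuOH–H2O) gives the arylacetic acid F3. Activation with t-BuCOCl/Et3N gives the mixed pivalic anhydride of the arylacetic acid F4. LiCl-promoted acylation of (S)-4-benzyl-1,3-oxazolidin-2-one (bought, or recovered from step 13) then comes back to the route at 12.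

Step 10 (double cyclisation). The benzylic cation next to a carbon bearing CH2OH can lose formaldehyde to give a stilbene, the trans/cis ratio may be poor, and MOM-derived formaldehyde can form formals. Fallback: the dihydrofuran is closed before the auxiliaries are removed, so that C3 carries an acyl group that cannot fragment. Setting out from 14, CF3CO2H–CH2Cl2 (0 °C → rt) removes the MOM and tert-butyl groups and cyclises the benzylic alcohol onto the phenol to give the trans-dihydrobenzofuran bis-imide carboxylic acid F5. Its lithium carboxylate (LiOH, 1 equiv) is reduced with LiBH4/MeOH in THF (both imides are reduced, the carboxylate is not) to the dihydroxy acid F6. F6 lactonises on acidification (1 M HCl, rt) and comes back to the route at 16; the two rings then form in separate operations.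

Step 12 (magnesium anti-aldol). α-Aryloxy imides are outside the proven scope, so the anti selectivity or the facial sense could fail. Fallback: the erythro unit is made by a boron syn-aldol in the enantiomeric auxiliary series followed by inversion of the carbinol. Setting out from 17 and 2, N-acylation of 2 (n-BuLi, ClCH2COCl, THF, −78 °C) gives (R)-4-benzyl-3-(chloroacetyl)-1,3-oxazolidin-2-one F7. Alkylation of 17 with F7 (K2CO3, NaI, acetone) gives the (R)-auxiliary aryloxyacetyl imide F8. The n-Bu2BOTf/i-Pr2NEt syn-aldol with 13 gives the (2R,3S) syn-aldol adduct F9. Mitsunobu inversion (4-nitrobenzoic acid, PPh3, diisopropyl azodicarboxylate, THF, 0 °C) gives the (2R,3R) 4-nitrobenzoate F10. Excess LiBH4 (THF–MeOH, 0 → 45 °C) then reduces the imide, cleaves the nitrobenzoate and reduces the methyl ester, and the sequence comes back to the route at 22.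

**Further compounds**
F1 | step 7 | tert-butyl (3R)-4-[(4R)-4-benzyl-2-oxo-1,3-oxazolidin-3-yl]-3-{[5-methoxy-4-(methoxymethoxy)-3-(prop-2-en-1-yl)phenyl]methyl}-4-oxobutanoate | CC(C)(C)OC(=O)C[C@@H](Cc1cc(CC=C)c(OCOC)c(OC)c1)C(=O)N1[C@H](Cc2ccccc2)COC1=O
F2 | step 7 | tert-butyl (3R)-4-[(4R)-4-benzyl-2-oxo-1,3-oxazolidin-3-yl]-3-{[5-methoxy-4-(methoxymethoxy)-3-(2-oxoethyl)phenyl]methyl}-4-oxobutanoate | CC(C)(C)OC(=O)C[C@@H](Cc1cc(CC=O)c(OCOC)c(OC)c1)C(=O)N1[C@H](Cc2ccccc2)COC1=O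
F3 | step 7 | {5-[(2R)-3-[(4R)-4-benzyl-2-oxo-1,3-oxazolidin-3-yl]-2-(2-tert-butoxy-2-oxoethyl)-3-oxopropyl]-3-methoxy-2-(methoxymethoxy)phenyl}acetic acid | CC(C)(C)OC(=O)C[C@@H](Cc1cc(CC(=O)O)c(OCOC)c(OC)c1)C(=O)N1[C@H](Cc2ccccc2)COC1=O
F4 | step 7 | mixed pivalic anhydride of F3 | CC(C)(C)OC(=O)C[C@@H](Cc1cc(CC(=O)OC(=O)C(C)(C)C)c(OCOC)c(OC)c1)C(=O)N1[C@H](Cc2ccccc2)COC1=O
F5 | step 10 | (3R)-4-[(4R)-4-benzyl-2-oxo-1,3-oxazolidin-3-yl]-3-{[(2S,3S)-2-[4-(benzyloxy)-3-methoxyphenyl]-3-{[(4S)-4-benzyl-2-oxo-1,3-oxazolidin-3-yl]carbonyl}-7-methoxy-2,3-dihydro-1-benzofuran-5-yl]methyl}-4-oxobutanoic acid | OC(=O)C[C@@H](Cc1cc(OC)c2c(c1)[C@H](C(=O)N1[C@@H](Cc3ccccc3)COC1=O)[C@@H](c1ccc(OCc3ccccc3)c(OC)c1)O2)C(=O)N1[C@H](Cc2ccccc2)COC1=O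
F6 | step 10 | (3R)-4-{(2S,3R)-2-[4-(benzyloxy)-3-methoxyphenyl]-3-(hydroxymethyl)-7-methoxy-2,3-dihydro-1-benzofuran-5-yl}-3-(hydroxymethyl)butanoic acid | OC(=O)C[C@@H](Cc1cc(OC)c2c(c1)[C@H](CO)[C@@H](c1ccc(OCc3ccccc3)c(OC)c1)O2)CO
F7 | step 12 | (R)-4-benzyl-3-(chloroacetyl)-1,3-oxazolidin-2-one | ClCC(=O)N1[C@H](Cc2ccccc2)COC1=O
F8 | step 12 | methyl 4-{2-[(4R)-4-benzyl-2-oxo-1,3-oxazolidin-3-yl]-2-oxoethoxy}-3-methoxybenzoate | COC(=O)c1ccc(OCC(=O)N2[C@H](Cc3ccccc3)COC2=O)c(OC)c1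
F9 | step 12 | methyl 4-{[(2R,3S)-1-[(4R)-4-benzyl-2-oxo-1,3-oxazolidin-3-yl]-3-[4-(benzyloxy)-3-methoxyphenyl]-3-hydroxy-1-oxopropan-2-yl]oxy}-3-methoxybenzoate | COc1cc([C@H](O)[C@H](C(=O)N2[C@H](Cc3ccccc3)COC2=O)Oc2ccc(C(=O)OC)cc2OC)ccc1OCc1ccccc1
F10 | step 12 | (1R,2R)-3-[(4R)-4-benzyl-2-oxo-1,3-oxazolidin-3-yl]-1-[4-(benzyloxy)-3-methoxyphenyl]-2-[2-methoxy-4-(methoxycarbonyl)phenoxy]-3-oxopropyl 4-nitrobenzoate | COc1cc([C@@H](OC(=O)c2ccc(cc2)[N+](=O)[O-])[C@H](C(=O)N2[C@H](Cc3ccccc3)COC2=O)Oc2ccc(C(=O)OC)cc2OC)ccc1OCc1ccccc1
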